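## Retrosynthetic overview
1. Target ⇐ one Lewis-acid unmasking (two O-benzyl groups and the peri 5-O-methyl group) of a 3-hydroxyflavone with ring A fully O-methylated and ring B as its dibenzyl ether.
2. Ring C (3-hydroxy-4-pyranone) ⇐ Algar–Flynn–Oyamada oxidative cyclisation of a 2'-hydroxychalcone, forming the O1–C2 bond and the C3–OH in one pot.
3. Chalcone ⇐ Claisen–Schmidt condensation of 2'-hydroxy-3',4',5',6'-tetramethoxyacetophenone (ring A, all oxygens in place) with 2,5-bis(benzyloxy)benzaldehyde (ring B).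
4. Aldehyde ⇐ double O-benzylation of 2,5-dihydroxybenzaldehyde.
5. Ring order: rings A and B are bought; ring C is the only ring formed (step 3).

Assumption: the target has no stereocentre, so the achiral compound as drawn is made, and 1-(2-hydroxy-3,4,5,6-tetramethoxyphenyl)ethan-1-one is taken as a catalogue item.

## Route

Step 1
Reactants: 1 2,5-dihydroxybenzaldehyde
Product: 3 2,5-bis(benzyloxy)benzaldehyde, via 5-benzyloxy-2-hydroxybenzaldehyde 2 (not isolated)
Conditions: BnBr (2.5 equiv), K2CO3 (3 equiv), DMF, 60 °C, 6 h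
Reagents that add atoms: benzyl bromide, BrCc1ccccc1
Why: Double Williamson ether synthesis (SN2 of the phenoxides on benzyl bromide), in which the free 5-OH reacts first and the hydrogen-bonded 2-OH follows on heating; the aldehyde is inert to carbonate and no stereocentre is formed.

Step 2
Reactants: 3 2,5-bis(benzyloxy)benzaldehyde; 4 1-(2-hydroxy-3,4,5,6-tetramethoxyphenyl)ethan-1-one
Product: 6 (E)-3-[2,5-bis(benzyloxy)phenyl]-1-(2-hydroxy-3,4,5,6-tetramethoxyphenyl)prop-2-en-1-one, via aldol adduct 5 (not isolated)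
Conditions: KOH (50% aq, 10 equiv), EtOH, rt, 48 h; then 1 M HCl, 0 °C
Reagents that add atoms: none
Why: Claisen–Schmidt (crossed aldol) condensation, in which the methyl ketone enolate of 4 adds to the non-enolisable aldehyde 3 and E1cB loss of water from 5 gives the conjugated E-enone under thermodynamic control; no stereocentre remains.

Step 3
Reactants: 6 (E)-3-[2,5-bis(benzyloxy)phenyl]-1-(2-hydroxy-3,4,5,6-tetramethoxyphenyl)prop-2-en-1-one
Product: 8 2-[2,5-bis(benzyloxy)phenyl]-3-hydroxy-5,6,7,8-tetramethoxy-4H-chromen-4-one, via trans-3-hydroxyflavanone 7 (not isolated)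
Conditions: 30% aq H2O2 (5 equiv), 2 M aq NaOH, MeOH/THF, 0 °C to rt, 6 h; then 1 M HCl
Reagents that add atoms: hydrogen peroxide, OO
Why: Algar–Flynn–Oyamada reaction, in which the phenoxide closes ring C by oxa-Michael addition, the enolate is hydroxylated by H2O2 to 7, and 7 is dehydrogenated in the flask to the 3-hydroxy-4-pyranone, erasing its two transient stereocentres; low temperature and excess peroxide hold back the competing aurone path.

Step 4
Reactants: 8 2-[2,5-bis(benzyloxy)phenyl]-3-hydroxy-5,6,7,8-tetramethoxy-4H-chromen-4-one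
Product: 9 2-(2,5-dihydroxyphenyl)-3,5-dihydroxy-6,7,8-trimethoxy-4H-chromen-4-one
Conditions: BCl3 (1 M in CH2Cl2, 8 equiv), pentamethylbenzene (6 equiv), CH2Cl2, −78 °C to 0 °C, 3 h, argon; then H2O/1 M HCl
Reagents that add atoms: none
Why: Lewis-acid ether cleavage, in which BCl3 removes both O-benzyl groups (benzyl cation trapped by pentamethylbenzene in a Friedel–Crafts alkylation) and, through a six-membered chelate with the C4 carbonyl, only the peri 5-O-methyl group, while the non-chelated 6-, 7- and 8-methoxy groups survive at 0 °C or below; no stereocentre is involved.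

## Compound list
1 | 2,5-dihydroxybenzaldehyde | O=Cc1cc(O)ccc1O | starting material
2 | 5-(benzyloxy)-2-hydroxybenzaldehyde | O=Cc1cc(OCc2ccccc2)ccc1O | intermediate
3 | 2,5-bis(benzyloxy)benzaldehyde | O=Cc1cc(OCc2ccccc2)ccc1OCc1ccccc1 | intermediate
4 | 1-(2-hydroxy-3,4,5,6-tetramethoxyphenyl)ethan-1-one | CC(=O)c1c(O)c(OC)c(OC)c(OC)c1OC | starting material
5 | racemic 3-[2,5-bis(benzyloxy)phenyl]-3-hydroxy-1-(2-hydroxy-3,4,5,6-tetramethoxyphenyl)propan-1-one (aldol adduct) | O=C(CC(O)c1cc(OCc2ccccc2)ccc1OCc1ccccc1)c1c(O)c(OC)c(OC)c(OC)c1OC | intermediate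
6 | (E)-3-[2,5-bis(benzyloxy)phenyl]-1-(2-hydroxy-3,4,5,6-tetramethoxyphenyl)prop-2-en-1-one | O=C(/C=C/c1cc(OCc2ccccc2)ccc1OCc1ccccc1)c1c(O)c(OC)c(OC)c(OC)c1OC | intermediate
7 | racemic trans-2-[2,5-bis(benzyloxy)phenyl]-3-hydroxy-5,6,7,8-tetramethoxy-2,3-dihydro-4H-chromen-4-one (2R,3R enantiomer drawn) | COc1c(OC)c(OC)c2c(c1OC)O[C@H](c1cc(OCc3ccccc3)ccc1OCc1ccccc1)[C@@H](O)C2=O | intermediate
8 | 2-[2,5-bis(benzyloxy)phenyl]-3-hydroxy-5,6,7,8-tetramethoxy-4H-chromen-4-one | COc1c(OC)c(OC)c2c(=O)c(O)c(-c3cc(OCc4ccccc4)ccc3OCc3ccccc3)oc2c1OC | intermediate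
9 | 2-(2,5-dihydroxyphenyl)-3,5-dihydroxy-6,7,8-trimethoxy-4H-chromen-4-one (achiral) | COc1c(OC)c(O)c2c(=O)c(O)c(-c3cc(O)ccc3O)oc2c1OC | target

## Summary
Total step count: 4.
Longest linear sequence: 4 steps (1 → 3 → 6 → 8 → 9).

Steps most likely to fail:

Step 3. A 6'-methoxy group on the chalcone and an ortho-substituted ring B both push the Algar–Flynn–Oyamada reaction towards the aurone. The fallback sets out from 6 and comes back at 8. Chalcone 6 is cyclodehydrogenated with catalytic I2 in DMSO at 120 °C to the flavone 2-[2,5-bis(benzyloxy)phenyl]-5,6,7,8-tetramethoxy-4H-chromen-4-one F1. The C2=C3 bond of F1 is epoxidised with dimethyldioxirane (acetone/CH2Cl2, 0 °C) to the racemic epoxide 2-[2,5-bis(benzyloxy)phenyl]-2,3-epoxy-5,6,7,8-tetramethoxychroman-4-one F2. Catalytic p-TsOH in CH2Cl2 then opens F2 at the benzylic C2–O bond, and loss of H-3 gives the 3-hydroxyflavone 8. Because the 3-OH is put in after ring C is closed, no aurone can form.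

Step 4. One-pot BCl3 unmasking may over-demethylate at C6 or C-benzylate the electron-rich rings. The fallback sets out from 8 and comes back at 9, and splits the deprotection into two orthogonal operations. Hydrogenolysis of 8 (H2 1 atm, 10% Pd/C, EtOAc/MeOH, rt) gives 2-(2,5-dihydroxyphenyl)-3-hydroxy-5,6,7,8-tetramethoxy-4H-chromen-4-one F3. Chelation-controlled demethylation of F3 with anhydrous AlCl3 in MeCN (rt to 50 °C, then dilute HCl, under argon) removes only the 5-O-methyl group next to the carbonyl and gives 9.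

Step 2. The Claisen–Schmidt condensation can stall, because the phenoxide of 4 makes the enolate hard to form and aldehyde 3 is ortho-substituted. The fallback sets out from 3 and 4 and comes back at 8, building the C-ring carbons by acyl transfer instead of aldol chemistry. Pinnick oxidation of 3 (NaClO2, NaH2PO4, 2-methyl-2-butene, t-BuOH/H2O) gives 2,5-bis(benzyloxy)benzoic acid F4. Steglich esterification of F4 with phenol 4 (EDC·HCl, DMAP, CH2Cl2) gives 2-acetyl-3,4,5,6-tetramethoxyphenyl 2,5-bis(benzyloxy)benzoate F5. Baker–Venkataraman rearrangement of F5 (KOH, pyridine, 50 °C) gives the diketone 1-[2,5-bis(benzyloxy)phenyl]-3-(2-hydroxy-3,4,5,6-tetramethoxyphenyl)propane-1,3-dione F6. Cyclodehydration of F6 (catalytic H2SO4, AcOH, 60 °C) gives the flavone 2-[2,5-bis(benzyloxy)phenyl]-5,6,7,8-tetramethoxy-4H-chromen-4-one F1. F1 is carried to 8 by the dimethyldioxirane epoxidation to the epoxide 2-[2,5-bis(benzyloxy)phenyl]-2,3-epoxy-5,6,7,8-tetramethoxychroman-4-one F2 and p-TsOH rearrangement described for step 3.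

## Further compounds
F1 | step 3 | 2-[2,5-bis(benzyloxy)phenyl]-5,6,7,8-tetramethoxy-4H-chromen-4-one | COc1c(OC)c(OC)c2c(=O)cc(-c3cc(OCc4ccccc4)ccc3OCc3ccccc3)oc2c1OC
F2 | step 3 | racemic 2-[2,5-bis(benzyloxy)phenyl]-2,3-epoxy-5,6,7,8-tetramethoxychroman-4-one | COc1c(OC)c(OC)c2c(c1OC)OC1(c3cc(OCc4ccccc4)ccc3OCc3ccccc3)OC1C2=O
F3 | step 4 | 2-(2,5-dihydroxyphenyl)-3-hydroxy-5,6,7,8-tetramethoxy-4H-chromen-4-one | COc1c(OC)c(OC)c2c(=O)c(O)c(-c3cc(O)ccc3O)oc2c1OC
F4 | step 2 | 2,5-bis(benzyloxy)benzoic acid | O=C(O)c1cc(OCc2ccccc2)ccc1OCc1ccccc1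
F5 | step 2 | 2-acetyl-3,4,5,6-tetramethoxyphenyl 2,5-bis(benzyloxy)benzoate | CC(=O)c1c(OC(=O)c2cc(OCc3ccccc3)ccc2OCc2ccccc2)c(OC)c(OC)c(OC)c1OC
F6 | step 2 | 1-[2,5-bis(benzyloxy)phenyl]-3-(2-hydroxy-3,4,5,6-tetramethoxyphenyl)propane-1,3-dione | O=C(CC(=O)c1cc(OCc2ccccc2)ccc1OCc1ccccc1)c1c(O)c(OC)c(OC)c(OC)c1OC
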